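**Plan**

Numbering: lactone carbonyl C1, C2 (methyl), C3 (enol oxygen), C4 (ring carbon of the ylidene), chain C5 (=CH) to C17 (CH2 on the furan); stereocentres C6 and C14.
Retrosynthesis: after unmasking the C3 enol (methyl ether) and the C14 carbinol (silyl ether), the butenolide is opened at O–C1 and re-closed as a C1–C4 bond. This is possible because C1–C4, with the C2 methyl and the C3 oxygen, are atom for atom the four-membered ring of a methyl-substituted squarate carrying C5 on its carbinol carbon.
Further cuts, in order: C4–C5 (C5 alkyllithium + 3-methoxy-4-methylcyclobutenedione), C8–C9 (alkyl Grignard + allylic bromide), C16–C17 (alkylborane + 3-(bromomethyl)furan); C8 itself comes from formaldehyde.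
Forward: linalool is silylated, joined to the furan and oxidised/brominated at C9; the C5–C8 Grignard is attached at C8–C9; C5 becomes an iodide, is lithiated and added to the squarate-derived dione. The only new ring, the butenolide, arises last by oxidative ring expansion and loss of acetic acid; two deprotections finish.
Stereochemistry: C14 is carried unchanged from (R)-linalool and C6 from (R)-3-bromo-2-methylpropan-1-ol (never alpha to a carbonyl). E-C10=C11 comes from the E-selective SeO2 oxidation of the prenyl terminus, and Z-C4=C5 from thermodynamic control (allylic strain against the C3 methoxy group).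

Key step: step 13

Assumption: the target is taken exactly as drawn (6S,14S; Z at C4=C5; E at C10=C11), and (R)-linalool and (R)-3-bromo-2-methylpropan-1-ol (the bromo alcohol of the Roche ester series) are bought as single enantiomers.

**Route**

Step 1
Reactants: 1 (R)-linalool
Product: 2 (3R)-3,7-dimethyl-3-(triethylsilyloxy)octa-1,6-diene
Conditions: TESOTf, 2,6-lutidine, CH2Cl2, −78 → 0 °C
Reagents that add atoms: triethylsilyl trifluoromethanesulfonate, CC[Si](CC)(CC)OS(=O)(=O)C(F)(F)F
Why: Silyl ether formation with a silyl triflate under 2,6-lutidine buffering is the standard way to cap a hindered tertiary alcohol; the C14 stereocentre is not touched and the base prevents ionisation of the tertiary allylic carbinol.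

Step 2
Reactants: 2 (3R)-3,7-dimethyl-3-(triethylsilyloxy)octa-1,6-diene; 3 3-(bromomethyl)furan
Product: 5 3-[(4S)-4,8-dimethyl-4-(triethylsilyloxy)non-7-en-1-yl]furan, via B-alkyl-9-BBN adduct 4 (not isolated)
Conditions: 9-BBN dimer, THF, 0 °C → rt; then 3, Pd(OAc)2 (4 mol%), PCy3 (8 mol%), K3PO4·H2O, THF, rt
Reagents that add atoms: none
Why: Hydroboration with 9-BBN is anti-Markovnikov and selects the monosubstituted vinyl group over the trisubstituted alkene, and the primary alkylborane then enters a B-alkyl Suzuki–Miyaura alkyl–alkyl cross-coupling with the furylmethyl bromide, a benzylic-type electrophile without beta-hydrogens that adds readily to zerovalent palladium carrying PCy3.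

Step 3
Reactants: 5 3-[(4S)-4,8-dimethyl-4-(triethylsilyloxy)non-7-en-1-yl]furan
Product: 6 (2E,6S)-9-(furan-3-yl)-2,6-dimethyl-6-(triethylsilyloxy)non-2-en-1-ol
Conditions: SeO2 (0.3 equiv), t-BuOOH, CH2Cl2, 0 °C → rt; then NaBH4, MeOH, 0 °C
Reagents that add atoms: SeO2, O=[Se]=O (transfers the oxygen); tert-butyl hydroperoxide, CC(C)(C)OO (restores the selenium oxidant and is the ultimate oxygen source)
Why: Riley allylic oxidation with catalytic SeO2 and t-BuOOH (ene reaction, then 2,3-sigmatropic shift) hydroxylates the (E)-methyl group of a prenyl terminus, which fixes the E geometry of C10=C11, and the NaBH4 treatment returns any over-oxidised enal to the alcohol.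

Step 4
Reactants: 6 (2E,6S)-9-(furan-3-yl)-2,6-dimethyl-6-(triethylsilyloxy)non-2-en-1-ol
Product: 8 3-[(4S,7E)-9-bromo-4,8-dimethyl-4-(triethylsilyloxy)non-7-en-1-yl]furan, via allylic mesylate 7 (not isolated)
Conditions: MsCl, Et3N, THF, −40 °C; then LiBr, THF, −40 → 0 °C
Reagents that add atoms: lithium bromide, [Li+].[Br-]
Why: Mesylation and in-situ SN2 displacement by bromide is the standard mild route from a primary allylic alcohol to its bromide without allylic transposition or loss of alkene geometry, and the basic medium spares silyl ether and furan.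

Step 5
Reactants: 9 (R)-3-bromo-2-methylpropan-1-ol
Product: 10 (R)-(3-bromo-2-methylpropoxy)triethylsilane
Conditions: TESCl, imidazole, CH2Cl2, 0 °C → rt
Reagents that add atoms: chlorotriethylsilane, CC[Si](Cl)(CC)CC
Why: Imidazole-promoted silylation of a primary alcohol is routine, and the stereocentre (later C6) is remote from the reacting oxygen.

Step 6
Reactants: 10 (R)-(3-bromo-2-methylpropoxy)triethylsilane
Product: 12 (S)-3-methyl-4-(triethylsilyloxy)butan-1-ol, via Grignard reagent 11 (not isolated)
Conditions: Mg, THF, rt → 45 °C; then (CH2O)n, THF, 0 °C → rt; aq. NH4Cl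
Reagents that add atoms: formaldehyde (used as paraformaldehyde), C=O
Why: Grignard formation and addition to formaldehyde is a standard one-carbon homologation that supplies C8; the methyl-bearing centre is beta to magnesium and cannot epimerise (its descriptor changes from R to S only because the substituent ranking changes).

Step 7
Reactants: 12 (S)-3-methyl-4-(triethylsilyloxy)butan-1-ol
Product: 14 (S)-(4-bromo-2-methylbutoxy)triethylsilane, via mesylate 13 (not isolated)
Conditions: MsCl, Et3N, THF, 0 °C; then LiBr, THF, 45 °C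
Reagents that add atoms: lithium bromide, [Li+].[Br-]
Why: Mesylation followed by SN2 displacement with LiBr (Finkelstein-type exchange) converts the unhindered primary alcohol to the bromide under conditions that leave the primary silyl ether intact.

Step 8
Reactants: 14 (S)-(4-bromo-2-methylbutoxy)triethylsilane; 8 3-[(4S,7E)-9-bromo-4,8-dimethyl-4-(triethylsilyloxy)non-7-en-1-yl]furan
Product: 16 3-[(4S,7E,12S)-4,8,12-trimethyl-4,13-bis(triethylsilyloxy)tridec-7-en-1-yl]furan, via Grignard reagent 15 (not isolated)
Conditions: 14, Mg, THF, rt → 45 °C; then added slowly to 8, Li2CuCl4 (5 mol%), THF, −78 → 0 °C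
Reagents that add atoms: none
Why: Copper-catalysed sp3–sp3 cross-coupling of a primary alkyl Grignard reagent with a primary allylic bromide (Li2CuCl4 catalysis) should proceed by alpha attack at C9 with retention of the E alkene, as is usual for head-to-tail terpenoid chain extension at low temperature.

Step 9
Reactants: 16 3-[(4S,7E,12S)-4,8,12-trimethyl-4,13-bis(triethylsilyloxy)tridec-7-en-1-yl]furan
Product: 17 (2S,6E,10S)-13-(furan-3-yl)-2,6,10-trimethyl-10-(triethylsilyloxy)tridec-6-en-1-ol
Conditions: PPTS (0.2 equiv), MeOH/CH2Cl2 (1:1), 0 °C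
Reagents that add atoms: none
Why: Acid-catalysed methanolysis of silyl ethers is governed by steric access to silicon, so the primary triethylsilyl ether should be cleaved well before the tertiary one at C14 (selective desilylation).

Step 10
Reactants: 17 (2S,6E,10S)-13-(furan-3-yl)-2,6,10-trimethyl-10-(triethylsilyloxy)tridec-6-en-1-ol
Product: 18 3-[(4S,7E,12S)-13-iodo-4,8,12-trimethyl-4-(triethylsilyloxy)tridec-7-en-1-yl]furan
Conditions: I2, PPh3, imidazole, CH2Cl2, 0 °C → rt, dark
Reagents that add atoms: iodine, [I][I]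
Why: Appel-type iodination (PPh3/I2/imidazole) converts the primary alcohol to the iodide by SN2 at C5 without touching the adjacent C6 stereocentre, and the imidazole buffer protects silyl ether and furan.

Step 11
Reactants: 19 dimethyl squarate
Product: 22 3-methoxy-4-methylcyclobut-3-ene-1,2-dione, via lithium alkoxide 20 (not isolated), via trifluoroacetate ester 21 (not isolated)
Conditions: MeLi, THF, −78 °C; then (CF3CO)2O, −78 °C; then H2O, −78 °C → rt
Reagents that add atoms: methyllithium, [Li]C; water, O
Why: 1,2-Addition of methyllithium to one carbonyl of the squarate ester, trifluoroacetylation of the alkoxide and hydrolytic loss of trifluoroacetate and methanol (an allylic oxygen transposition through a methoxy-stabilised cyclobutenyl cation) is the standard entry to 3-alkoxy-4-alkylcyclobutenediones.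

Step 12
Reactants: 18 3-[(4S,7E,12S)-13-iodo-4,8,12-trimethyl-4-(triethylsilyloxy)tridec-7-en-1-yl]furan; 22 3-methoxy-4-methylcyclobut-3-ene-1,2-dione
Product: 24 4-hydroxy-3-methoxy-2-methyl-4-[(2S,6E,10S)-13-(furan-3-yl)-2,6,10-trimethyl-10-(triethylsilyloxy)tridec-6-en-1-yl]cyclobut-2-en-1-one (both carbinol epimers), via alkyllithium 23 (not isolated)
Conditions: 18, t-BuLi (2.1 equiv), Et2O/pentane, −78 °C; then cannulated into 22 (1.3 equiv), THF, −78 °C; aq. NH4Cl, −78 °C
Reagents that add atoms: none
Why: Iodine–lithium exchange of a primary iodide with two equivalents of t-BuLi is faster at −78 °C than furan metalation, and the alkyllithium should add 1,2 to the carbonyl flanked by the methoxy-bearing carbon (the more electrophilic one, since the other carbonyl is a vinylogous ester), so that methyl and methoxy end up on C2 and C3; the new carbinol centre C4 forms as both epimers, which does not matter because it becomes sp2 in step 13.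

Step 13
Reactants: 24 4-hydroxy-3-methoxy-2-methyl-4-[(2S,6E,10S)-13-(furan-3-yl)-2,6,10-trimethyl-10-(triethylsilyloxy)tridec-6-en-1-yl]cyclobut-2-en-1-one
Product: 26 (5Z)-5-[(2S,6E,10S)-13-(furan-3-yl)-2,6,10-trimethyl-10-(triethylsilyloxy)tridec-6-en-1-ylidene]-4-methoxy-3-methylfuran-2(5H)-one, via 5-acetoxybutenolide 25 (not isolated)
Conditions: Pb(OAc)4 (1.1 equiv), toluene, 0 °C → rt; then DBU (2 equiv), rt
Reagents that add atoms: none
Why: The tertiary cyclobutenol exchanges with an acetate of Pb(OAc)4 to give a tetravalent lead alkoxide, which fragments with release of ring strain: the C4–C1 bond (carbinol carbon to ring carbonyl) breaks, lead leaves as divalent Pb(OAc)2, C4 becomes a ketone and C1 an acylium (or acyl radical) centre held cis to it by the C2=C3 alkene. The ketone oxygen then captures C1, closing the five-membered lactone through the new O–C1 bond (a 5-exo closure onto the digonal acylium carbon, in effect an intramolecular O-acylation), and acetate adds to the resulting ring oxocarbenium ion at C4 to give acetoxybutenolide 25. DBU then removes acetic acid across C4–C5, the only direction open because C3 carries no hydrogen, to give the conjugated ylidene. The closest known reaction type is the Pb(OAc)4 oxidative ring expansion of 4-hydroxycyclobut-2-enones to 5-acetoxy- and 5-ylidene-furan-2(5H)-ones, of which this is a direct application. No stereocentre is formed (the carbinol epimers of 24 converge), and the Z geometry should result as the thermodynamic one because an E chain would suffer allylic strain against the C3 methoxy group, while the short, mild base treatment is meant to leave the C6 centre next to the new alkene untouched. The selectivity required is oxidation at the cyclobutenol only; it rests on fast alkoxide exchange and strain-driven fragmentation at or below room temperature, where Pb(OAc)4 should not acetoxylate the 3-alkylfuran or the C10=C11 alkene, and on the silyl ether that keeps the C14 oxygen away from lead.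

Step 14
Reactants: 26 (5Z)-5-[(2S,6E,10S)-13-(furan-3-yl)-2,6,10-trimethyl-10-(triethylsilyloxy)tridec-6-en-1-ylidene]-4-methoxy-3-methylfuran-2(5H)-one
Product: 27 (5Z)-5-[(2S,6E,10S)-13-(furan-3-yl)-10-hydroxy-2,6,10-trimethyltridec-6-en-1-ylidene]-4-methoxy-3-methylfuran-2(5H)-one
Conditions: HF·pyridine, pyridine, THF, 0 °C → rt
Reagents that add atoms: none
Why: Fluoride-mediated desilylation with pyridine-buffered HF·pyridine cleaves the tertiary silyl ether at C14 without acid strong enough to harm the furan or ionise the tertiary carbinol.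

Step 15
Reactants: 27 (5Z)-5-[(2S,6E,10S)-13-(furan-3-yl)-10-hydroxy-2,6,10-trimethyltridec-6-en-1-ylidene]-4-methoxy-3-methylfuran-2(5H)-one
Product: 28 (5Z)-5-[(2S,6E,10S)-13-(furan-3-yl)-10-hydroxy-2,6,10-trimethyltridec-6-en-1-ylidene]-4-hydroxy-3-methylfuran-2(5H)-one (target)
Conditions: LiCl (10 equiv), DMF, 90 °C; then 1 M HCl work-up
Reagents that add atoms: none
Why: SN2 O-demethylation by chloride in a dipolar aprotic solvent (Krapcho-type dealkylation) should work because the enol ether is a vinylogous methyl carbonate whose leaving group is the stabilised tetronate anion, and acidification then frees the tetronic acid with the thermodynamically preferred Z ylidene retained.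

**Compound list**

1 | (R)-linalool | C=C[C@](C)(O)CCC=C(C)C | starting material
2 | (3R)-3,7-dimethyl-3-(triethylsilyloxy)octa-1,6-diene | C=C[C@](C)(O[Si](CC)(CC)CC)CCC=C(C)C | intermediate
3 | 3-(bromomethyl)furan | BrCc1ccoc1 | starting material
4 | 9-[(3S)-3,7-dimethyl-3-(triethylsilyloxy)oct-6-en-1-yl]-9-borabicyclo[3.3.1]nonane | CC(C)=CCC[C@@](C)(O[Si](CC)(CC)CC)CCB1C2CCCC1CCC2 | intermediate (not isolated)
5 | 3-[(4S)-4,8-dimethyl-4-(triethylsilyloxy)non-7-en-1-yl]furan | CC(C)=CCC[C@@](C)(O[Si](CC)(CC)CC)CCCc1ccoc1 | intermediate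
6 | (2E,6S)-9-(furan-3-yl)-2,6-dimethyl-6-(triethylsilyloxy)non-2-en-1-ol | OC/C(C)=C/CC[C@@](C)(O[Si](CC)(CC)CC)CCCc1ccoc1 | intermediate
7 | (2E,6S)-9-(furan-3-yl)-2,6-dimethyl-6-(triethylsilyloxy)non-2-en-1-yl methanesulfonate | CS(=O)(=O)OC/C(C)=C/CC[C@@](C)(O[Si](CC)(CC)CC)CCCc1ccoc1 | intermediate (not isolated)
8 | 3-[(4S,7E)-9-bromo-4,8-dimethyl-4-(triethylsilyloxy)non-7-en-1-yl]furan | BrC/C(C)=C/CC[C@@](C)(O[Si](CC)(CC)CC)CCCc1ccoc1 | intermediate
9 | (R)-3-bromo-2-methylpropan-1-ol | OC[C@@H](C)CBr | starting material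
10 | (R)-(3-bromo-2-methylpropoxy)triethylsilane | CC[Si](CC)(CC)OC[C@@H](C)CBr | intermediate
11 | [(R)-2-methyl-3-(triethylsilyloxy)propyl]magnesium bromide | CC[Si](CC)(CC)OC[C@@H](C)C[Mg]Br | intermediate (not isolated)
12 | (S)-3-methyl-4-(triethylsilyloxy)butan-1-ol | CC[Si](CC)(CC)OC[C@@H](C)CCO | intermediate
13 | (S)-3-methyl-4-(triethylsilyloxy)butyl methanesulfonate | CC[Si](CC)(CC)OC[C@@H](C)CCOS(C)(=O)=O | intermediate (not isolated)
14 | (S)-(4-bromo-2-methylbutoxy)triethylsilane | CC[Si](CC)(CC)OC[C@@H](C)CCBr | intermediate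
15 | [(S)-3-methyl-4-(triethylsilyloxy)butyl]magnesium bromide | CC[Si](CC)(CC)OC[C@@H](C)CC[Mg]Br | intermediate (not isolated)
16 | 3-[(4S,7E,12S)-4,8,12-trimethyl-4,13-bis(triethylsilyloxy)tridec-7-en-1-yl]furan | CC[Si](CC)(CC)OC[C@@H](C)CCC/C(C)=C/CC[C@@](C)(O[Si](CC)(CC)CC)CCCc1ccoc1 | intermediate
17 | (2S,6E,10S)-13-(furan-3-yl)-2,6,10-trimethyl-10-(triethylsilyloxy)tridec-6-en-1-ol | OC[C@@H](C)CCC/C(C)=C/CC[C@@](C)(O[Si](CC)(CC)CC)CCCc1ccoc1 | intermediate
18 | 3-[(4S,7E,12S)-13-iodo-4,8,12-trimethyl-4-(triethylsilyloxy)tridec-7-en-1-yl]furan | IC[C@@H](C)CCC/C(C)=C/CC[C@@](C)(O[Si](CC)(CC)CC)CCCc1ccoc1 | intermediate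
19 | dimethyl squarate (3,4-dimethoxycyclobut-3-ene-1,2-dione) | COC1=C(OC)C(=O)C1=O | starting material
20 | lithium 2,3-dimethoxy-1-methyl-4-oxocyclobut-2-en-1-olate | COC1=C(OC)C(C)([O-])C1=O.[Li+] | intermediate (not isolated)
21 | 2,3-dimethoxy-1-methyl-4-oxocyclobut-2-en-1-yl trifluoroacetate | COC1=C(OC)C(C)(OC(=O)C(F)(F)F)C1=O | intermediate (not isolated)
22 | 3-methoxy-4-methylcyclobut-3-ene-1,2-dione | COC1=C(C)C(=O)C1=O | intermediate
23 | C5 lithium reagent of 18, [(2R,6E,10S)-13-(furan-3-yl)-2,6,10-trimethyl-10-(triethylsilyloxy)tridec-6-en-1-yl]lithium (same spatial arrangement as 18; descriptor changes with the ranking) | [Li]C[C@@H](C)CCC/C(C)=C/CC[C@@](C)(O[Si](CC)(CC)CC)CCCc1ccoc1 | intermediate (not isolated)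
24 | 4-hydroxy-3-methoxy-2-methyl-4-[(2S,6E,10S)-13-(furan-3-yl)-2,6,10-trimethyl-10-(triethylsilyloxy)tridec-6-en-1-yl]cyclobut-2-en-1-one (both carbinol epimers) | COC1=C(C)C(=O)C1(O)C[C@@H](C)CCC/C(C)=C/CC[C@@](C)(O[Si](CC)(CC)CC)CCCc1ccoc1 | intermediate
25 | 2-[(2S,6E,10S)-13-(furan-3-yl)-2,6,10-trimethyl-10-(triethylsilyloxy)tridec-6-en-1-yl]-3-methoxy-4-methyl-5-oxo-2,5-dihydrofuran-2-yl acetate (both ring epimers) | CC1=C(OC)C(OC(C)=O)(C[C@@H](C)CCC/C(C)=C/CC[C@@](C)(O[Si](CC)(CC)CC)CCCc2ccoc2)OC1=O | intermediate (not isolated)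
26 | (5Z)-5-[(2S,6E,10S)-13-(furan-3-yl)-2,6,10-trimethyl-10-(triethylsilyloxy)tridec-6-en-1-ylidene]-4-methoxy-3-methylfuran-2(5H)-one | CC1=C(OC)/C(=C/[C@@H](C)CCC/C(C)=C/CC[C@@](C)(O[Si](CC)(CC)CC)CCCc2ccoc2)OC1=O | intermediate
27 | (5Z)-5-[(2S,6E,10S)-13-(furan-3-yl)-10-hydroxy-2,6,10-trimethyltridec-6-en-1-ylidene]-4-methoxy-3-methylfuran-2(5H)-one | CC1=C(OC)/C(=C/[C@@H](C)CCC/C(C)=C/CC[C@@](C)(O)CCCc2ccoc2)OC1=O | intermediate
28 | (5Z)-5-[(2S,6E,10S)-13-(furan-3-yl)-10-hydroxy-2,6,10-trimethyltridec-6-en-1-ylidene]-4-hydroxy-3-methylfuran-2(5H)-one | CC1=C(O)/C(=C/[C@@H](C)CCC/C(C)=C/CC[C@@](C)(O)CCCc2ccoc2)OC1=O | target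

**Count and risks**

Total step count: 15. Longest linear sequence: 11 steps from (R)-linalool (steps 1–4, 8–10, 12–15).

Steps most likely to fail:

1. Step 13 (oxidative ring expansion). What may go wrong: acetoxylation of the furan or of the C10=C11 alkene by Pb(OAc)4 in competition with alkoxide fragmentation, sluggish or unselective loss of acetic acid from 25, or base-induced epimerisation at C6 through the extended enolate. Fallback (sets out from 24, returns at 26): the oxidant is removed from the ring-forming event. Heating 24 in toluene at reflux should open the four-membered ring electrocyclically to a vinylketene that is trapped by its own hydroxyl group, giving after tautomerisation the butenolide 5-alkyl-4-methoxy-3-methylfuran-2(5H)-one F1 (both ring epimers, one oxidation level below 26). Deprotonation with LiN(i-Pr)2 (THF, −78 °C) should give the lithium 2-furanolate F2, which PhSeCl selenenylates at the ring carbon next to oxygen to give the phenylselenide F3. One equivalent of mCPBA at −78 °C should give the selenoxide F4, which on warming with i-Pr2NH loses PhSeOH by syn-elimination toward C5, the only carbon with beta-hydrogens, to give 26.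

2. Step 2 (alkyl–alkyl Suzuki coupling). What may go wrong: slow transmetalation of the alkylborane against decomposition or homocoupling of the labile furylmethyl bromide, or protodeboronation, leaving the C16–C17 bond unformed. Fallback (sets out from 2, returns at 5): the borane becomes the precursor of a Grignard nucleophile for a copper-catalysed coupling. Alkylborane 4 is oxidised (NaOH, H2O2) to the primary alcohol (3R)-3,7-dimethyl-3-(triethylsilyloxy)oct-6-en-1-ol F5, which PPh3/I2/imidazole converts to the iodide triethyl{[(3R)-1-iodo-3,7-dimethyloct-6-en-3-yl]oxy}silane F6. Magnesium in THF should give the Grignard reagent [(3R)-3,7-dimethyl-3-(triethylsilyloxy)oct-6-en-1-yl]magnesium iodide F7, which is coupled with 3 under Li2CuCl4 catalysis (THF, −78 → 0 °C) to give 5.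

3. Step 12 (alkyllithium addition to the dione). What may go wrong: metalation of the furan 2-position during iodine–lithium exchange, deprotonation of the dione's methyl group instead of addition, or attack at the vinylogous-ester carbonyl. Fallback (sets out from 17, returns at 26): the four-membered ring is set aside and the C4–C5 bond is made by the classical tetronate aldol route. Dess–Martin periodinane (NaHCO3, CH2Cl2) oxidises 17 to the aldehyde (2S,6E,10S)-13-(furan-3-yl)-2,6,10-trimethyl-10-(triethylsilyloxy)tridec-6-enal F8. Separately, 3-methyltetronic acid is O-methylated (dimethyl sulfate, K2CO3, acetone) to 4-methoxy-3-methylfuran-2(5H)-one F9. LiN(i-Pr)2 at −78 °C should give its lithium enolate F10, which adds to F8 to give the aldol adduct F11 (diastereomers). MsCl/Et3N gives the methanesulfonate F12, and DBU eliminates methanesulfonic acid to give 26, the Z isomer again being the thermodynamic one.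

**Further compounds**

F1 | step 13 | 5-[(2S,6E,10S)-13-(furan-3-yl)-2,6,10-trimethyl-10-(triethylsilyloxy)tridec-6-en-1-yl]-4-methoxy-3-methylfuran-2(5H)-one (both ring epimers) | CC1=C(OC)C(C[C@@H](C)CCC/C(C)=C/CC[C@@](C)(O[Si](CC)(CC)CC)CCCc2ccoc2)OC1=O
F2 | step 13 | lithium 2-furanolate of F1 | [Li+].[O-]c1oc(C[C@@H](C)CCC/C(C)=C/CC[C@@](C)(O[Si](CC)(CC)CC)CCCc2ccoc2)c(OC)c1C
F3 | step 13 | 5-(phenylselanyl) derivative of F1 | CC1=C(OC)C([Se]c2ccccc2)(C[C@@H](C)CCC/C(C)=C/CC[C@@](C)(O[Si](CC)(CC)CC)CCCc2ccoc2)OC1=O
F4 | step 13 | selenoxide of F3 | CC1=C(OC)C([Se](=O)c2ccccc2)(C[C@@H](C)CCC/C(C)=C/CC[C@@](C)(O[Si](CC)(CC)CC)CCCc2ccoc2)OC1=O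
F5 | step 2 | (3R)-3,7-dimethyl-3-(triethylsilyloxy)oct-6-en-1-ol | CC(C)=CCC[C@@](C)(O[Si](CC)(CC)CC)CCO
F6 | step 2 | triethyl{[(3R)-1-iodo-3,7-dimethyloct-6-en-3-yl]oxy}silane | CC(C)=CCC[C@@](C)(O[Si](CC)(CC)CC)CCI
F7 | step 2 | [(3R)-3,7-dimethyl-3-(triethylsilyloxy)oct-6-en-1-yl]magnesium iodide | CC(C)=CCC[C@@](C)(O[Si](CC)(CC)CC)CC[Mg]I
F8 | step 12 | (2S,6E,10S)-13-(furan-3-yl)-2,6,10-trimethyl-10-(triethylsilyloxy)tridec-6-enal | O=C[C@@H](C)CCC/C(C)=C/CC[C@@](C)(O[Si](CC)(CC)CC)CCCc1ccoc1
F9 | step 12 | 4-methoxy-3-methylfuran-2(5H)-one | COC1=C(C)C(=O)OC1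
F10 | step 12 | lithium 4-methoxy-3-methylfuran-2-olate | [Li+].[O-]c1occ(OC)c1C
F11 | step 12 | 5-[(2S,6E,10S)-13-(furan-3-yl)-1-hydroxy-2,6,10-trimethyl-10-(triethylsilyloxy)tridec-6-en-1-yl]-4-methoxy-3-methylfuran-2(5H)-one (diastereomers) | COC1=C(C)C(=O)OC1C(O)[C@@H](C)CCC/C(C)=C/CC[C@@](C)(O[Si](CC)(CC)CC)CCCc1ccoc1
F12 | step 12 | methanesulfonate of F11 | COC1=C(C)C(=O)OC1C(OS(C)(=O)=O)[C@@H](C)CCC/C(C)=C/CC[C@@](C)(O[Si](CC)(CC)CC)CCCc1ccoc1
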